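All constants belong to no real substance; the run is a simulation.

A ratio of 33.0 stands over this board: by that factor the first step, with the whole charge turned to product, outruns the second step.

all flasks: starting material 20 mM

| charge | remark | time |
|---|---|---|
| red | one stirred flow tank at steady state, fed with the mixture as stated, mean residence time 8.0 h |  |
| ochre | a closed flask charged with all of it at once and left for 8.0 h | 8.0 h |
| amber | a single well-mixed tank run continuously and read at steady state, 80.0 h in it on average |  |

    starting material + 2 product → 3 product (k1 = 57 L² mol⁻² min⁻¹)
    starting material → product (k2 = 6.9 × 10⁻⁴ min⁻¹)

* the set-up with the highest amount of product at the outlet or at the end, in percent of the starting material put in ("none" if the first two lie within 2 percentage points) (red / ochre / amber / none)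
* amount of product at the outlet or at the end, in percent of the starting material put in, red
* amount of product at the outlet or at the end, in percent of the starting material put in, ochre
* amount of product at the outlet or at the end, in percent of the starting material put in, amber

- where a step has two of a species, its rate is k times that concentration squared, and two are used at each turn
- the stated concentrations are those of everything mixed, before any reaction; amounts are the same in each set-up
- run time (ochre): 8.0 h

Call y the fraction of the charge that is product and x the fraction left. Each bit of x is consumed with the constant 6.9 × 10⁻⁴ min⁻¹ plus 0.0228 min⁻¹ times the square of y.

One colleague takes the closed-flask view: ochre runs at full speed, y at its top, for 8.0 h, which leaves 0.00127% of the charge. A tank, by its balance, leaves one over one plus constant times residence time, which at an equal time is more than that.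

I side with the other colleague: ochre begins with y at nothing. The second step must carry y to 0.174, where the two steps run equally, and that takes about 4.20 h. The first step then needs about 4.20 h to cross. The sum is the start-up time 8.40 h, the induction period of an autocatalysis. It is longer than ochre's 8.0 h, so I place ochre last without a number.

Red and amber, as tanks at steady state, sit at their outlet y, with no start-up to pass. For red, with a residence time equal to 8.0 h, a first pass with y at its top leaves 8.15%. Putting the resulting y back into the balance leaves 9.47%, so red gives 90.5%. Amber, by the first pass, gives 99.1%.

The forecast names amber, with 90.2% for red against my 90.5%, 83.9% for ochre and 99.1% for amber, on the ground that “the flask must first creep through a slow start on the weak uncatalysed step”.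

The simulation gives 90.2% for red, 83.9% for ochre and 99.1% for amber, so amber stands first.

In ochre the second step made the first product and the first step followed as product gathered. At 8.0 h, still short of the start-up time of 8.40 h, 16.1% of the charge stood unreacted, and a run to 8.35 h already moves the answer by 5 points. The closed-flask view holds for a long run of ochre: left for 80.0 h, about ten times its start-up time, ochre gives 100%, above the 99.1% of amber, whose residence time is the same on average.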